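Amounts first: the midnight run was charged with 0.071 M of solid substrate, the autumn run with 0.11 M, and the new flask gets 0.051 M, less than either.

| flask | solid substrate | remark | time |
|---|---|---|---|
| midnight | 0.071 M | run made earlier |  |
| autumn | 0.11 M | run made earlier |  |
| flask | 0.051 M |  | 8.0 d |

| run | time / d | intermediate A / % | product / % | solid substrate / % |
|---|---|---|---|---|
| midnight | 0.833 | 4.0 | 0 | 87.5 |
| midnight | 1.67 | 6.5 | 5.4 | 72.5 |
| midnight | 3.00 | 7.3 | 19.6 | 51.5 |
| midnight | 5.00 | 7.9 | 50.1 | 21.5 |
| midnight | 10.0 | 0 | 98.9 | 0.1 |
| autumn | 0.833 | 3.5 | 0.2 | 91.6 |
| autumn | 1.67 | 5.7 | 0.9 | 83.3 |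
| autumn | 3.00 | 5.1 | 12.6 | 68.3 |
| autumn | 5.00 | 4.9 | 32.6 | 47.6 |
| autumn | 10.0 | 2.7 | 82.2 | 1.4 |

(scatter of a reading: 1 percentage point)

- as a solid, counted per litre of solution: solid substrate
- at the start none of the solid substrate is in solution
- a reading or a percentage of product counts all its forms, free or not

* time, not beyond 8.0 d, at which the flask holds most intermediate A
* the amount of intermediate A, in percent of the solid substrate charged, at that time

What does intermediate A do in the midnight run? It sits flat, 7.3% at 3.00 d and 7.9% at 5.00 d, averaging 7.60%, with 21.5% of the solid still there.

And in the autumn run? It is flat again, but lower, averaging 5.00%.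

Is that gap scatter? No: it is 2.6 percentage points, against a scatter of 1 point per reading. The midnight share is 1.52 times the autumn share, and the autumn charge is 1.55 times the midnight charge, so in these two runs the share read off goes about inversely with the charge.

What follows for the new flask? Run share times run charge over flask charge, averaged over both runs, gives 10.7%: this is the plateau share, the fraction of the charge held as intermediate A while solid remains.

How long does it last? The solid falls by 0.158 /d of its charge in the midnight run and 0.106 /d in the autumn run. Scaled the same way, that is 0.224 /d in the new flask, so its solid lasts about 4.46 d.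

And the exact time of the peak? That is the weak spot: these readings give a flat top, not a sharp time, so I commit to a window from about 3.00 d to 4.46 d.

The forecast says 11% at 4.6 d, adding “The plateau is flat, so the time is loosely defined”. The new flask gives 11.0% at 3.35 d.

    starting material → intermediate A (k = 5.40 × 10⁻⁵ /s)
    intermediate A → intermediate B (k = 2.30 × 10⁻⁵ /s)
    intermediate B → intermediate C (k = 3.10 × 10⁻⁵ /s)
    intermediate C → product (k = 1.50 × 10⁻⁵ /s)
    solid substrate ⇌ starting material, rate k5*(cs5 - [starting material]) while solid is left; crystals form when [starting material] > cs5 (solubility = 21.0 mM, k = 7.10 × 10⁻⁶ /s)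
    starting material + product ⇌ idle adduct, settled at all times (K = 10.0 /M)

In the new flask at 3.35 d, starting material stands at 4.70% of the charge and intermediate A at 11.0%, beside the plateau share of 10.7%. Intermediate A is made at 0.219 /d and used at 0.219 /d, as fractions of the charge, the balance called a steady state, and the new flask still holds 11.0% at 4.00 d. A neighbour flask charged with 0.13 M still holds 29.6% of its charge as solid at 8.00 d; the plateau share scaled to it is 4.20%, and that flask shows 4.33%.

The earlier runs and the new flask come from a simulation for an exercise; scatter was added.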